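(All constants come from no measurement.)

At early times the nucleophile stood as its protonated form, and by my reckoning dissociation set 0.213 mM of it free, so the question was how much free nucleophile the free base would buy.

| setting | alder | larch |
|---|---|---|
| electrophile | 20 mM | 20 mM |
| free base | 22.0 mM | 44.0 mM |
| protonated nucleophile | 24.0 mM | 24.0 mM |
| time | 2.5 h | 2.5 h |

    electrophile + nucleophile ⇌ acid set free + product (K1 = 0.37, k1 = 0.011 M⁻¹ s⁻¹)
    nucleophile + acid set free ⇌ protonated nucleophile, settled at all times (K2 = 5.3 × 10⁵ M⁻¹)
    acid set free + free base ⇌ salt of the base (K3 = 63000 M⁻¹, k3 = 0.22 M⁻¹ s⁻¹)

* part of the electrophile that has reacted at the end, alder
* part of the electrophile that has reacted at the end, larch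
* what raising the concentration of free base from its lowest to its highest value here does to the part of the electrophile that has reacted (changes below 5 percentage points count as none) (it falls / no change / it rises)

Overall each product took two free base, so alder's 22.0 mM of free base covered 11.0 mM of product, less than its 20 mM of electrophile, and free base was the limiting reagent in alder. Larch's free base covered 22.0 mM of product, more than its 20 mM of electrophile, so electrophile was the limiting reagent in larch. I kept the books per electrophile reacted, alder first. Entry one: each electrophile that reacted took one nucleophile and left one product and one acid set free. Entry two: that acid, kept at balance, protonated another nucleophile, so each electrophile cost two free nucleophiles. Entry three: each acid the free base took out of the balance gave one free nucleophile back.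

I called N* the free-nucleophile level at which these entries cancel, a steady state: the square root of (rate constant of the base's step × free base × protonated nucleophile) over (two × rate constant of the first step × electrophile × constant of the balance). At the charges it came to 0.706 mM.

The square of the level closes on N* with a time of 18.9 min, shorter than the 2.5 h of the run, so I let the electrophile react at N* throughout. The part reacted is the first step's rate constant × N* × time, which gave 6.99% for alder. The books closed with 93.0% still electrophile and about 3.50 mM of salt of the base: two per product, plus the free nucleophile standing.

Larch, with twice the free base, had N* = 0.998 mM and 9.88%. The gap of 2.9 percentage points is smaller than 5 points, so I called it no change. The level starts below N* and the charges fall, so I took both figures as high.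

The forecast gave 6% for alder, 8.5% for larch and no change, holding that “Doubling the base raises free nucleophile only by about the square root of two”.

The simulation gave 5.84% for alder and 8.22% for larch: no change, with a change of 2.4 points. Free nucleophile in alder stood at 0.661 mM after 1.25 h and 0.650 mM after 2.50 h, against the N* of 0.706 mM. For the neighbour flask, alder with 88 mM of free base, N* came to 1.41 mM, twice alder's. That flask held 1.32 mM of free nucleophile after 2.50 h, with 11.5% of its electrophile reacted.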